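**Strategy.** Ring A is not acylated; it is built around an ester that already exists. Cutting the ring A bonds C1–C2 and C5–C6 exposes an undecyl-substituted ynoate (ring carbons C1 and C6, with the carboxyl carbon on C1) and a dimedone-derived 1,3-bis(silyloxy)diene (C2–C5). One thermal operation, [4+2] addition followed by loss of 2-methylpropene, should deliver the benzoate with oxygen on C2 and C4 and the undecyl group on C6. The precursor is the (R)-11-[3,5-bis(benzyloxy)phenyl]undecan-4-yl ester of tetradec-2-ynoic acid. Its single stereocentre comes from (R)-2-propyloxirane, and ring B is carried as its bis(benzyl) ether.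

Key step: step 7

Remark: ring A is numbered with the ester-bearing carbon as C1, the oxygenated carbons as C2 and C4 and the undecyl-bearing carbon as C6; the cycloadduct of step 7 forms as two bridgehead diastereomers that converge on one arene, so its SMILES carries no bridgehead descriptors.

**Step 1**
Reactants: 1 3,5-bis(benzyloxy)benzyl bromide; 2 1-bromo-5-chloropentane
Product: 4 1,3-bis(benzyloxy)-5-(6-chlorohexyl)benzene, via (5-chloropentyl)magnesium bromide 3 (not isolated)
Conditions: 2, Mg, THF, rt; then 1, Li2CuCl4 (3 mol%), THF, −10 °C to rt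
Reagents that add atoms: none
Why: Magnesium inserts selectively into the C–Br bond of 2, and the resulting primary Grignard reagent should couple with the benzylic bromide under Li2CuCl4 catalysis (Kochi-type copper-catalysed sp3–sp3 cross-coupling) much faster than with an alkyl chloride, so the chloride end survives for step 2.

**Step 2**
Reactants: 4 1,3-bis(benzyloxy)-5-(6-chlorohexyl)benzene; 5 (R)-2-propyloxirane
Product: 7 (R)-11-[3,5-bis(benzyloxy)phenyl]undecan-4-ol, via arylhexylmagnesium chloride 6 (not isolated)
Conditions: 4, Mg (activated with a little 1,2-dibromoethane), THF, reflux; then CuI (10 mol%), 5, THF, −30 to 0 °C; aq NH4Cl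
Reagents that add atoms: none
Why: Copper-catalysed Grignard opening of a monosubstituted epoxide is an SN2 attack at the unsubstituted CH2 carbon, so no bond to the stereogenic carbon is broken and the (R) configuration of 5 becomes the (R) configuration of the carbinol carbon, the benzyl ethers being inert to the organomagnesium reagent.

**Step 3**
Reactants: 8 tridec-1-yne
Product: 10 tetradec-2-ynoic acid, via lithium tridec-1-ynide 9 (not isolated)
Conditions: n-BuLi, THF, −78 °C; CO2 (gas), −78 °C to rt; 1 M HCl
Reagents that add atoms: carbon dioxide, O=C=O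
Why: Lithiation of the terminal alkyne and carboxylation of the acetylide with CO2 is the standard entry to alk-2-ynoic acids and touches no other functional group.

**Step 4**
Reactants: 10 tetradec-2-ynoic acid; 7 (R)-11-[3,5-bis(benzyloxy)phenyl]undecan-4-ol
Product: 11 (R)-11-[3,5-bis(benzyloxy)phenyl]undecan-4-yl tetradec-2-ynoate
Conditions: DCC, DMAP (5 mol%), CH2Cl2, 0 °C to rt
Reagents that add atoms: none
Why: Steglich esterification (carbodiimide activation, catalytic DMAP) acylates the unhindered secondary hydroxyl at oxygen, so the C–O bond of the stereocentre is untouched and the (R) configuration is retained; low temperature and a small DMAP loading limit conjugate addition to the ynoate.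

**Step 5**
Reactants: 12 5,5-dimethylcyclohexane-1,3-dione (dimedone)
Product: 13 5,5-dimethyl-3-(trimethylsilyloxy)cyclohex-2-en-1-one
Conditions: HMDS, imidazole (cat.), toluene, reflux; distillation
Reagents that add atoms: hexamethyldisilazane, C[Si](C)(C)N[Si](C)(C)C
Why: The strongly enolised 1,3-dione is O-silylated by hexamethyldisilazane under imidazole catalysis (silyl enol ether formation), ammonia being the only by-product.

**Step 6**
Reactants: 13 5,5-dimethyl-3-(trimethylsilyloxy)cyclohex-2-en-1-one
Product: 15 5,5-dimethyl-1,3-bis(trimethylsilyloxy)cyclohexa-1,3-diene, via lithium dienolate 14 (not isolated)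
Conditions: LiN(i-Pr)2 (LDA), THF, −78 °C; TMSCl, −78 °C to rt; pentane, filtration, distillation
Reagents that add atoms: chlorotrimethylsilane, C[Si](C)(C)Cl
Why: Kinetic deprotonation of the vinylogous silyl ester by LDA and O-silylation of the lithium dienolate (silyl enol ether formation) gives the 1,3-bis(silyloxy)diene, and because the two ring CH2 groups flanking the gem-dimethyl carbon are equivalent in the dimedone skeleton only one such diene can arise.

**Step 7**
Reactants: 11 (R)-11-[3,5-bis(benzyloxy)phenyl]undecan-4-yl tetradec-2-ynoate; 15 5,5-dimethyl-1,3-bis(trimethylsilyloxy)cyclohexa-1,3-diene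
Product: 18 (R)-11-[3,5-bis(benzyloxy)phenyl]undecan-4-yl 2,4-dihydroxy-6-undecylbenzoate, via bicyclo[2.2.2]octadiene adduct 16 (not isolated), via bis(trimethylsilyl) ether 17 (not isolated)
Conditions: 15 (4 equiv), neat, sealed tube, 150 °C; then 1 M HCl, THF, rt
Reagents that add atoms: none
Why: The electron-rich diene 15 and the electron-poor alkyne of 11 should combine in a concerted, normal-electron-demand Diels–Alder reaction to give the bicyclo[2.2.2]octa-2,5-diene 16, which at the same temperature loses its CMe2–CH2 bridge as 2-methylpropene by retro-[4+2] (Alder–Rickert sequence) because an aromatic ring is gained, and dilute acid then hydrolyses the two labile aryl silyl ethers of 17. The closest known reaction type is the thermal cycloaddition–cycloreversion of alk-2-ynoate esters with bis(silyloxy)cyclohexadienes derived from cyclohexane-1,3-diones, which gives 2,4-dioxygenated benzoates. Ring A is closed by intermolecular [4+2] annulation of four diene carbons (C2–C5) onto two alkyne carbons (C1 and C6), the bonds C1–C2 and C5–C6 being made together. No stereocentre is created in the isolated product: the bridgehead centres of 16 vanish on aromatisation, and the carbinol carbon set in step 2 is remote from every reacting atom and cannot epimerise under heat or dilute acid. The selectivity needed is regiochemical and is secured by matched polarisation: the unsubstituted diene terminus, the vinylogous terminus of both silyloxy groups and the site of the largest HOMO coefficient, bonds to the undecyl-bearing β-carbon of the ynoate (largest LUMO coefficient), so the silyloxy-bearing terminus ends up next to the ester carbon and the second oxygen para to it. Because the ester is made before the arene, the di-ortho-substituted benzoate never has to be acylated.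

**Step 8**
Reactants: 18 (R)-11-[3,5-bis(benzyloxy)phenyl]undecan-4-yl 2,4-dihydroxy-6-undecylbenzoate
Product: 19 (R)-11-(3,5-dihydroxyphenyl)undecan-4-yl 2,4-dihydroxy-6-undecylbenzoate
Conditions: H2 (1 atm), Pd/C (10 wt% palladium on carbon), EtOAc–EtOH, rt
Reagents that add atoms: none
Why: Palladium-catalysed hydrogenolysis cleaves the two benzylic C–O bonds of ring B to the free phenols, while the non-benzylic ester C–O bond, the arenes and the stereocentre are inert under these neutral conditions.

**Compound list**
1 | 3,5-bis(benzyloxy)benzyl bromide | BrCc1cc(OCc2ccccc2)cc(OCc2ccccc2)c1 | starting material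
2 | 1-bromo-5-chloropentane | ClCCCCCBr | starting material
3 | (5-chloropentyl)magnesium bromide | ClCCCCC[Mg]Br | intermediate (not isolated)
4 | 1,3-bis(benzyloxy)-5-(6-chlorohexyl)benzene | ClCCCCCCc1cc(OCc2ccccc2)cc(OCc2ccccc2)c1 | intermediate
5 | (R)-2-propyloxirane | CCC[C@@H]1CO1 | starting material
6 | {6-[3,5-bis(benzyloxy)phenyl]hexyl}magnesium chloride | Cl[Mg]CCCCCCc1cc(OCc2ccccc2)cc(OCc2ccccc2)c1 | intermediate (not isolated)
7 | (R)-11-[3,5-bis(benzyloxy)phenyl]undecan-4-ol | CCC[C@@H](O)CCCCCCCc1cc(OCc2ccccc2)cc(OCc2ccccc2)c1 | intermediate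
8 | tridec-1-yne | CCCCCCCCCCCC#C | starting material
9 | lithium tridec-1-yn-1-ide | CCCCCCCCCCCC#C[Li] | intermediate (not isolated)
10 | tetradec-2-ynoic acid | CCCCCCCCCCCC#CC(=O)O | intermediate
11 | (R)-11-[3,5-bis(benzyloxy)phenyl]undecan-4-yl tetradec-2-ynoate | CCCCCCCCCCCC#CC(=O)O[C@H](CCC)CCCCCCCc1cc(OCc2ccccc2)cc(OCc2ccccc2)c1 | intermediate
12 | 5,5-dimethylcyclohexane-1,3-dione (dimedone) | CC1(C)CC(=O)CC(=O)C1 | starting material
13 | 5,5-dimethyl-3-(trimethylsilyloxy)cyclohex-2-en-1-one | CC1(C)CC(=O)C=C(O[Si](C)(C)C)C1 | intermediate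
14 | lithium 3,3-dimethyl-5-(trimethylsilyloxy)cyclohexa-1,5-dien-1-olate | [Li]OC1=CC(C)(C)CC(O[Si](C)(C)C)=C1 | intermediate (not isolated)
15 | 5,5-dimethyl-1,3-bis(trimethylsilyloxy)cyclohexa-1,3-diene | C[Si](C)(C)OC1=CC(O[Si](C)(C)C)=CC(C)(C)C1 | intermediate
16 | (R)-11-[3,5-bis(benzyloxy)phenyl]undecan-4-yl 8,8-dimethyl-1,5-bis(trimethylsilyloxy)-3-undecylbicyclo[2.2.2]octa-2,5-diene-2-carboxylate (both bridgehead diastereomers) | C[Si](C)(C)OC12C=C(O[Si](C)(C)C)C(C(C)(C)C1)C(CCCCCCCCCCC)=C2C(=O)O[C@H](CCC)CCCCCCCc1cc(OCc2ccccc2)cc(OCc2ccccc2)c1 | intermediate (not isolated)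
17 | (R)-11-[3,5-bis(benzyloxy)phenyl]undecan-4-yl 2,4-bis(trimethylsilyloxy)-6-undecylbenzoate | CCCCCCCCCCCc1cc(O[Si](C)(C)C)cc(O[Si](C)(C)C)c1C(=O)O[C@H](CCC)CCCCCCCc1cc(OCc2ccccc2)cc(OCc2ccccc2)c1 | intermediate (not isolated)
18 | (R)-11-[3,5-bis(benzyloxy)phenyl]undecan-4-yl 2,4-dihydroxy-6-undecylbenzoate | CCCCCCCCCCCc1cc(O)cc(O)c1C(=O)O[C@H](CCC)CCCCCCCc1cc(OCc2ccccc2)cc(OCc2ccccc2)c1 | intermediate
19 | (R)-11-(3,5-dihydroxyphenyl)undecan-4-yl 2,4-dihydroxy-6-undecylbenzoate | CCCCCCCCCCCc1cc(O)cc(O)c1C(=O)O[C@H](CCC)CCCCCCCc1cc(O)cc(O)c1 | target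

**Totals.** Total step count: 8. Longest linear sequence: 5 steps (1, 2, 4, 7, 8).

**Steps most likely to fail**

Step 7. The β-alkyl ynoate may add too slowly at a temperature the diene tolerates, so that hydrolysis or thermal decomposition of the diene outruns the cycloaddition. The fallback sets out from alcohol 7 and returns at target 19, building ring A by cross-coupling and acyl transfer instead of cycloaddition. 2,4,6-Trihydroxybenzoic acid (purchased) would be condensed with acetone in trifluoroacetic anhydride and trifluoroacetic acid to give 5,7-dihydroxy-2,2-dimethyl-4H-1,3-benzodioxin-4-one F1. Mitsunobu benzylation (BnOH, PPh3, DIAD) of its non-chelated hydroxyl would give 7-(benzyloxy)-5-hydroxy-2,2-dimethyl-4H-1,3-benzodioxin-4-one F2. Tf2O and pyridine would then give 7-(benzyloxy)-2,2-dimethyl-4-oxo-4H-1,3-benzodioxin-5-yl trifluoromethanesulfonate F3. B-alkyl Suzuki–Miyaura coupling of F3 with 9-undecyl-9-borabicyclo[3.3.1]nonane F4 (from undec-1-ene and 9-BBN-H), using Pd(dppf)Cl2 and K3PO4 in THF–water, would give 7-(benzyloxy)-2,2-dimethyl-5-undecyl-4H-1,3-benzodioxin-4-one F5. The sodium alkoxide of 7 (NaH, THF) would open F5 at the lactone carbonyl with loss of acetone, the C–O bond of the stereocentre staying intact. This would give (R)-11-[3,5-bis(benzyloxy)phenyl]undecan-4-yl 4-(benzyloxy)-2-hydroxy-6-undecylbenzoate F6. The hydrogenolysis conditions of step 8 would then remove all three benzyl groups to reach 19.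

Step 2. Magnesium insertion into the primary C–Cl bond may be slow or incomplete and accompanied by Wurtz-type homocoupling, which would waste the enantiopure epoxide. The fallback sets out from epoxide 5 and returns at alcohol 7, replacing the organomagnesium of ring B by a palladium-catalysed coupling. Purchased hex-5-enylmagnesium bromide would open 5 under CuI catalysis at the CH2 carbon to give (R)-undec-10-en-4-ol F7. Excess 9-BBN-H would hydroborate the terminal alkene and borylate the hydroxyl, giving the bis-boryl adduct (R)-9-{[11-(9-borabicyclo[3.3.1]nonan-9-yl)undecan-4-yl]oxy}-9-borabicyclo[3.3.1]nonane F8. B-alkyl Suzuki–Miyaura coupling of F8 with purchased 1,3-bis(benzyloxy)-5-bromobenzene (Pd(dppf)Cl2, aq NaOH, THF, 60 °C) would form the aryl–C11 bond and release the hydroxyl on work-up to give 7.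

Step 4. The carbodiimide-activated ynoic acid may suffer conjugate addition of DMAP or rearrange to the N-acylurea before the secondary alcohol attacks. The fallback sets out from chloride 4 and returns at ester 11, activating the alcohol instead of the acid. Grignard reagent 6 would be added to purchased (S)-2-propyloxirane under the CuI conditions of step 2 to give (S)-11-[3,5-bis(benzyloxy)phenyl]undecan-4-ol F9. Mitsunobu esterification of F9 with acid 10 (PPh3, DIAD, THF, 0 °C) would give 11 with inversion at the carbinol carbon, and no acyl-activated ynoate would be exposed to a nucleophilic catalyst.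

**Further compounds**
F1 | step 7 | 5,7-dihydroxy-2,2-dimethyl-4H-1,3-benzodioxin-4-one | CC1(C)OC(=O)c2c(O)cc(O)cc2O1
F2 | step 7 | 7-(benzyloxy)-5-hydroxy-2,2-dimethyl-4H-1,3-benzodioxin-4-one | CC1(C)OC(=O)c2c(O)cc(OCc3ccccc3)cc2O1
F3 | step 7 | 7-(benzyloxy)-2,2-dimethyl-4-oxo-4H-1,3-benzodioxin-5-yl trifluoromethanesulfonate | CC1(C)OC(=O)c2c(OS(=O)(=O)C(F)(F)F)cc(OCc3ccccc3)cc2O1
F4 | step 7 | 9-undecyl-9-borabicyclo[3.3.1]nonane | CCCCCCCCCCCB1C2CCCC1CCC2
F5 | step 7 | 7-(benzyloxy)-2,2-dimethyl-5-undecyl-4H-1,3-benzodioxin-4-one | CCCCCCCCCCCc1cc(OCc2ccccc2)cc2OC(C)(C)OC(=O)c12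
F6 | step 7 | (R)-11-[3,5-bis(benzyloxy)phenyl]undecan-4-yl 4-(benzyloxy)-2-hydroxy-6-undecylbenzoate | CCCCCCCCCCCc1cc(OCc2ccccc2)cc(O)c1C(=O)O[C@H](CCC)CCCCCCCc1cc(OCc2ccccc2)cc(OCc2ccccc2)c1
F7 | step 2 | (R)-undec-10-en-4-ol | CCC[C@@H](O)CCCCCC=C
F8 | step 2 | (R)-9-{[11-(9-borabicyclo[3.3.1]nonan-9-yl)undecan-4-yl]oxy}-9-borabicyclo[3.3.1]nonane | CCC[C@@H](OB1C2CCCC1CCC2)CCCCCCCB1C2CCCC1CCC2
F9 | step 4 | (S)-11-[3,5-bis(benzyloxy)phenyl]undecan-4-ol | CCC[C@H](O)CCCCCCCc1cc(OCc2ccccc2)cc(OCc2ccccc2)c1
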